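## Analysis of the target

Malayenolide D (36) is a briarane diterpenoid. A cyclohexane (ring A, C1 and C10–C14) is trans-fused along C1–C10 to a ten-membered carbocycle (C1–C10), which carries a Z-trisubstituted C5=C6 alkene and is fused at C7–C8 to an α-methyl butenolide (C7, C8, C17, C19, O). There are seven stereocentres: the quaternary C1 (methyl C15), C2 (senecioate), C7 (lactone carbinol), C10, the epoxide carbons C11 and C12, and C14 (acetate). On ring A the C14 acetate is cis to the C1–C2 bond and trans to the C1 methyl, C9 on C10 is trans to C2, and the epoxide oxygen lies on the face of the C1 methyl and C9, opposite the acetate; C2 and C7 sit on the medium ring and must be related to ring A across it. The trisubstituted epoxide is sensitive to Brønsted and Lewis acids, the butenolide to base (H7 is γ to the lactone carbonyl and doubly allylic), the senecioate can slip out of conjugation, and two different secondary esters must be placed on C2 and C14 without scrambling. The hard parts are the quaternary C1 wedged between three stereocentres, the strained ten-membered ring, and the order in which epoxide, esters and lactone appear. The route rests on ring A: C14 (oxygenated), C1 (quaternary, bearing the one-carbon branch C2) and C10 (bearing C9) are contiguous on a six-membered ring with the methyl-bearing C11 next to C10, which is the imprint of a cycloaddition between a 1-oxygenated 4-methyl diene and a β-substituted α-methyl enal.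

## Retrosynthetic reasoning

**C6–C7 and the lactone C–O bond (36 ⇒ 34).** C7 is a carbinol carbon flanked by the C5=C6 alkene, so the ten-membered ring is opened there to a Z-alkenyl iodide and an aldehyde. The C19 ester is cis to C7 on the C8=C17 alkene, so the alkoxide formed on ring closure lactonises by itself and 34 can carry both esters and the epoxide. The forward step must close a medium ring and set C7.

**The butenolide carbons (34 ⇒ 32 ⇒ 30 ⇒ 29 ⇒ 27 ⇒ 25).** C7 is traced back to a vinyl group (oxidative cleavage), attached to C8 by substitution of a β-keto ester enol triflate, and C8–C17 to an ester enolate aldol on aldehyde 25. All of this grows from the two-carbon arm C9–C8 of ring A. Copper is used for the C7–C8 bond and palladium is avoided, because the alkenyl iodide is already present. The silyl-to-acetyl exchange at C14 (30 ⇒ 32) is placed after the last carbanion step.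

**The epoxide (24 ⇒ 23).** The two C–O bonds at C11 and C12 are cut back to the C11=C12 alkene. The C8 hydroxyl sits on the C9 arm, which is on the required face, so it can deliver the oxygen. The alkenyl iodide and the enoate are not addressed by a directed oxidant.

**C2 ester, C2 stereocentre and C3–C4 (22 ⇒ 21 ⇒ 20 ⇒ 14 + 18).** The senecioate comes off to alcohol 21, and the C2 stereocentre is traced to ketone 20 so that a chiral reagent sets it next to the quaternary carbon. C3–C4 is cut to methyl ketone 14 and allylic bromide 18: C1 is quaternary, so 14 has a single enolate, and 18 (from 15) brings the Z-alkenyl iodide ready-made.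

**Alkene transposition (14 ⇒ 12 ⇒ 10).** The cycloaddition leaves the alkene at C12=C13. It is moved by hydration at C12 and dehydration toward the tertiary C11–H. A plain borane would place boron next to the allylic oxygen (C13), so a rhodium-catalysed hydroboration is used. It is run at the methyl ketone stage, before the alkenyl iodide exists and where the dehydrating agent has nothing else to attack.

**C2–C3 (10 ⇒ 9 ⇒ 8).** The methyl ketone comes from the aldehyde by methyl Grignard addition and oxidation. A C3 organometallic carrying the whole chain would not tolerate the alkenyl iodide.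

**Ring A (8 ⇒ 2 + 7).** C1–C14 and C10–C11 are cut in one retro-[4+2]. This removes the ring, the quaternary carbon and the C14/C1/C10 triad at once and leaves two achiral acyclic fragments.

**Fragments.** Diene 2 comes from 1 by silyl dienol ether formation. Enal 7 comes from 3 by monoprotection to 4, oxidation to 5 and Wittig olefination with 6.

## Alternatives that were turned down

**Alternative 1:** The C1–C10 bond is cut transannularly, back to the fourteen-membered epoxy cembranoid A1. Forward, Et2AlCl would ionise the C1–C14 epoxide at C1, the Z-C10=C11 alkene would attack through C10, and loss of H12 would give the 14-hydroxy-11-ene briarane A2.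
- For: it is biomimetic, forms ring A and the ten-membered ring together, and delivers the C11=C12 alkene and the free C14 hydroxyl directly. On this point it is stronger than the chosen route, which needs two steps to move the alkene and a separate macrocyclisation.
- Against: A1 is itself a macrocycle carrying the butenolide, a Z-trisubstituted alkene, a defined trisubstituted epoxide and the C2 ester, and no short access to it is evident. The C11 cation formed after C–C bonding can lose H10, H12 or a C20 proton. The C1 cation can suffer hydride shift, or capture by the neighbouring senecioate carbonyl, before the alkene arrives. The more nucleophilic C5=C6 alkene competes. The trans relation of C2 and C9 depends entirely on how the large ring folds.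
- Comparison: the chosen cycloaddition fixes the same relations by the geometry of two alkenes and by suprafacial addition. What it offers in place of the alternative's brevity is predictability at C1, C10 and C14.

**Alternative 2:** The butenolide is cut at C8–C9 and C17–C19. Forward, the ring A Grignard reagent A3 would add anti across the alkyne of alkynol A4 under CuI catalysis, and the resulting alkenylmagnesium would be carboxylated to the Z-γ-hydroxy enoic acid A5.
- For: three components are joined in one step, the tetrasubstituted alkene geometry follows from the hydroxyl-directed anti addition, and C7 arrives enantiopure with A4. Here it is stronger than the chosen route, where C7 is left to substrate control in the ring closure.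
- Against: A3 is a β-branched primary Grignard reagent that must be formed and kept next to an epoxide. Directed carbomagnesiation of propargylic alcohols works best with allyl, vinyl and aryl reagents and is sluggish with hindered alkyl ones. The step presupposes a fully built ring A with its quaternary carbon, which is the part of the molecule that needs a strategy. The ten-membered ring must still be closed afterwards on a substrate with a free acid.
- Comparison: the chosen route solves ring A first, in one step from achiral materials, and builds the same alkene geometry by chelation in two defensible steps. It gives up the reagent-controlled C7.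

**Alternative 3:** The ten-membered ring is cut at C4–C5. Forward, cathodic reduction of the N-hydroxyphthalimide ester A6 with NiCl2·glyme and 2,2'-bipyridine would release a C4 radical, to be captured by the alkenylnickel formed at the C5 bromide, giving the silyl-protected macrocycle A7.
- For: the ring closes at a bond that bears no stereocentre, C7 and the butenolide are in place beforehand, and the coupling tolerates esters. On stereochemical risk in the ring closure it is stronger than the chosen route.
- Against: a primary radical has to find a nickel centre across a forming ten-membered ring. Hydrogen abstraction, dimerisation, and conjugate addition of the radical to the butenolide or the alkene are all faster in principle than a medium-ring closure. The butenolide and the alkenyl bromide are reducible at the cathode, and the Z geometry can be lost at nickel. The intramolecular, medium-ring version of this coupling has no close precedent, and ring A must again be made by other means.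
- Comparison: the chosen ring closure is a two-electron alkenylchromium addition, a type with precedent for nine- and ten-membered carbocycles. It accepts an uncertain C7 in exchange for a ring closure that should actually take place.

Key step: step 5

Remarks on the chemistry:
- Atom numbers are briarane numbers.
- The antipode of the oxazaborolidinium catalyst in step 5 is the one that exposes the enal face that is Si at C1 and Re at C10. By the usual formyl C–H···O binding model this is taken to be the (R)-prolinol-derived catalyst; the mirror-image catalyst is used if the first adduct proves antipodal.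
- Compounds 9 and 26 are carried as mixtures of epimers at centres that the next oxidation removes.

## Route

Step 1
Reactants: 1 (E)-pent-2-enal
Product: 2 (1E,3E)-1-(tert-butyldimethylsilyloxy)penta-1,3-diene
Conditions: TBSOTf, Et3N, Et2O, 0 °C → rt
Reagents that add atoms: tert-butyldimethylsilyl trifluoromethanesulfonate, CC(C)(C)[Si](C)(C)OS(=O)(=O)C(F)(F)F
Why: Silyl dienol ether formation: O-silylation of the enal and γ-deprotonation of the oxocarbenium ion by the amine; the extended s-trans arrangement favours the 1E,3E isomer, and any 3Z isomer cannot reach the s-cis conformation and stays behind in step 5.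

Step 2
Reactants: 3 propane-1,3-diol
Product: 4 3-(4-methoxybenzyloxy)propan-1-ol
Conditions: NaH (1 equiv), 4-methoxybenzyl chloride, Bu4NI (cat.), THF/DMF, 0 °C → rt, diol in excess
Reagents that add atoms: 4-methoxybenzyl chloride, COc1ccc(CCl)cc1
Why: Williamson etherification; the excess of diol should hold the reaction at the monoether.

Step 3
Reactants: 4 3-(4-methoxybenzyloxy)propan-1-ol
Product: 5 3-(4-methoxybenzyloxy)propanal
Conditions: DMP, NaHCO3, CH2Cl2, 0 °C → rt
Reagents that add atoms: none
Why: Dess–Martin oxidation under buffered, non-basic conditions, which should not trigger β-elimination of the alkoxy group.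

Step 4
Reactants: 5 3-(4-methoxybenzyloxy)propanal; 6 2-(triphenylphosphoranylidene)propanal
Product: 7 (E)-5-(4-methoxybenzyloxy)-2-methylpent-2-enal
Conditions: toluene, 90 °C
Reagents that add atoms: none
Why: Wittig olefination with a stabilised ylide, E-selective; the formyl group of the ylide is deactivated by conjugation with the ylide carbon and the product enal is less electrophilic than 5, so a single olefination is expected.

Step 5
Reactants: 2 (1E,3E)-1-(tert-butyldimethylsilyloxy)penta-1,3-diene; 7 (E)-5-(4-methoxybenzyloxy)-2-methylpent-2-enal
Product: 8 (1R,2S,5R,6S)-2-(tert-butyldimethylsilyloxy)-6-[2-(4-methoxybenzyloxy)ethyl]-1,5-dimethylcyclohex-3-ene-1-carbaldehyde (ring A aldehyde; ring carbons 1, 2, 3, 4, 5, 6 are C1, C14, C13, C12, C11, C10)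
Conditions: (R)-1-(2-methylphenyl)-3,3-diphenyltetrahydro-1H,3H-pyrrolo[1,2-c][1,3,2]oxazaborole protonated by HN(SO2CF3)2 (20 mol%), 2 in excess, CH2Cl2, −78 → −40 °C
Reagents that add atoms: none
Why: Binding of the formyl oxygen of 7 to the cationic boron lowers the LUMO of the s-trans enal, and 2 adds in a concerted but asynchronous [4+2] cycloaddition in which C11, the terminus with the largest HOMO coefficient, bonds first to the β-carbon C10 and the oxygenated terminus C14 then closes onto C1. The closest known reaction type is the Lewis acid-catalysed, including oxazaborolidinium-catalysed enantioselective, Diels–Alder reaction of α-methyl enals with 1-silyloxy dienes. Ring A closes as a six-membered carbocycle by suprafacial addition to both components, the C1–C14 bond completing the ring. C14 and C11 come out cis because both substituents are E on the diene; formyl on C1 and C9 on C10 come out trans because the enal is E. The formyl group ends cis to the silyloxy group because the Lewis acid-bound carbonyl lies under the diene (endo); the exo preference that α-methyl enals show with cyclopentadiene stems from its bridging methylene, which is absent here. The absolute configuration follows from shielding of one enal face by the catalyst, so that the diene adds to the face that is Si at C1 and Re at C10. The step needs ortho regiochemistry, which the silyloxy donor secures, together with endo and facial selectivity; the new quaternary centre cannot epimerise afterwards.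

Step 6
Reactants: 8 ring A aldehyde
Product: 9 methyl carbinols (8 with CHO replaced by CH(OH)CH3, both C2 epimers)
Conditions: MeMgBr, THF, −78 → 0 °C; aq. NH4Cl
Reagents that add atoms: methylmagnesium bromide, C[Mg]Br
Why: Grignard addition to a hindered, non-enolisable aldehyde brings in C3; the C2 configuration is irrelevant because the carbinol is oxidised next.

Step 7
Reactants: 9 methyl carbinols
Product: 10 ring A methyl ketone (8 with CHO replaced by C(=O)CH3)
Conditions: DMP, NaHCO3, CH2Cl2, rt
Reagents that add atoms: none
Why: Dess–Martin oxidation; with C1 quaternary the β-silyloxy ketone cannot eliminate or epimerise.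

Step 8
Reactants: 10 ring A methyl ketone
Product: 12 ring A hydroxy ketone (C13 now CH2; 12-OH anti to the 14-silyloxy group, trans to the C11 methyl and cis to H11), via catechol boronate 11 (not isolated)
Conditions: catecholborane, RhCl(PPh3)3 (5 mol%), THF, 0 → 20 °C; then NaOH, H2O2, 0 °C
Reagents that add atoms: hydrogen peroxide, OO
Why: Rhodium-catalysed hydroboration–oxidation, in which an alkene reacts ahead of a hindered ketone; with an allylic silyl ether on a cyclohexene the catalysed reaction places boron on the distal carbon anti to the oxygen, here C12, instead of the proximal C13 that uncatalysed boranes favour. The same position and face are the least hindered ones (remote from quaternary C1, opposite the pseudoaxial silyloxy group and the C11 methyl), and oxidation proceeds with retention.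

Step 9
Reactants: 12 ring A hydroxy ketone
Product: 14 Δ11 methyl ketone (C11=C12 alkene, C13 CH2), via sulfamate ester 13 (not isolated)
Conditions: Burgess reagent (methyl N-(triethylammoniosulfonyl)carbamate), toluene, 20 → 70 °C
Reagents that add atoms: none
Why: Burgess dehydration, a syn elimination: the C12 oxygen and the tertiary H11 are cis, so the trisubstituted C11=C12 alkene is expected as the major (Zaitsev) product and the transient C11 stereocentre is erased. Elimination toward C13 only regenerates 10, which can be returned to step 8.

Step 10
Reactants: 15 prop-2-yn-1-ol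
Product: 17 (Z)-3-iodo-2-methylprop-2-en-1-ol, via cyclic alkenylmagnesium alkoxide 16 (not isolated)
Conditions: MeMgBr (2.5 equiv), CuI (10 mol%), Et2O/THF, −10 °C → rt; then I2, −10 °C
Reagents that add atoms: methylmagnesium bromide, C[Mg]Br; iodine, II
Why: Copper-catalysed anti carbomagnesiation of the propargylic alkoxide gives a five-membered alkenylmagnesium chelate, so magnesium and then iodine end cis to the CH2O group; iodinolysis proceeds with retention. This fixes the Z geometry of the future C5=C6 alkene.

Step 11
Reactants: 17 (Z)-3-iodo-2-methylprop-2-en-1-ol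
Product: 18 (Z)-3-bromo-1-iodo-2-methylprop-1-ene
Conditions: CBr4, PPh3, CH2Cl2, 0 °C
Reagents that add atoms: tetrabromomethane, BrC(Br)(Br)Br
Why: Appel reaction at a primary allylic alcohol; the alkene geometry is not touched.

Step 12
Reactants: 14 Δ11 methyl ketone; 18 (Z)-3-bromo-1-iodo-2-methylprop-1-ene
Product: 20 chain ketone (C2 ketone carrying C3H2–C4H2–C5(CH3)=C6H–I, iodine cis to C4), via lithium enolate 19 (not isolated)
Conditions: LiN(iPr)2 (1.05 equiv), THF, −78 °C; then 18, DMPU, −78 → −20 °C
Reagents that add atoms: none
Why: Kinetic enolate alkylation: C1 is quaternary, so the methyl group is the only enolisable position and the β-silyloxy group cannot be expelled; SN2 attack on the primary allylic bromide forms C3–C4 and leaves the alkenyl iodide untouched.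

Step 13
Reactants: 20 chain ketone
Product: 21 (2S)-alcohol
Conditions: (R)-1-methyl-3,3-diphenyltetrahydro-1H,3H-pyrrolo[1,2-c][1,3,2]oxazaborole (20 mol%), catecholborane, toluene, −78 °C
Reagents that add atoms: none
Why: Corey–Bakshi–Shibata reduction: the catalyst distinguishes the tertiary-alkyl side (C1) from the primary side (C3), and the (R)-catalyst should deliver hydride to give the 2S carbinol under reagent control. Catecholborane at −78 °C does not hydroborate the alkenes.

Step 14
Reactants: 21 (2S)-alcohol
Product: 22 senecioate (2-O-(3-methylbut-2-enoyl) derivative of 21)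
Conditions: 3-methylbut-2-enoyl chloride, pyridine, 4-(dimethylamino)pyridine (cat.), CH2Cl2, 0 °C → rt
Reagents that add atoms: 3-methylbut-2-enoyl chloride, CC(C)=CC(=O)Cl
Why: Nucleophile-catalysed acylation of a hindered secondary alcohol; pyridine is used in place of a trialkylamine so that the acyl chloride is not converted into the vinylketene that leads to the deconjugated ester.

Step 15
Reactants: 22 senecioate
Product: 23 primary alcohol (C8–OH)
Conditions: DDQ, CH2Cl2/pH 7 buffer, 0 °C → rt
Reagents that add atoms: none
Why: Oxidative cleavage of the 4-methoxybenzyl ether by hydride abstraction and hydrolysis; the buffer keeps the acidic hydroquinone from adding the new hydroxyl to the C11=C12 alkene.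

Step 16
Reactants: 23 primary alcohol
Product: 24 epoxy alcohol (11,12-epoxide syn to C9 and the C1 methyl, anti to the 14-silyloxy group)
Conditions: VO(acac)2 (10 mol%), t-BuOOH, CH2Cl2, 0 °C → rt
Reagents that add atoms: tert-butyl hydroperoxide, CC(C)(C)OO
Why: Vanadium-catalysed hydroxyl-directed epoxidation: the C8 hydroxyl is tethered through C9 to the face of ring A on which the epoxide is required, and the opposite face is shielded by the axial silyloxy group, so oxygen should be delivered to the correct face of C11=C12. The alkenyl iodide and the enoate are not directed and stay intact; the epoxy alcohol cannot cyclise because backside attack would have to come from the other face.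

Step 17
Reactants: 24 epoxy alcohol
Product: 25 epoxy aldehyde (C8 aldehyde)
Conditions: DMP, NaHCO3, CH2Cl2, 0 °C
Reagents that add atoms: none
Why: Dess–Martin oxidation under buffered conditions that the epoxide and the esters tolerate.

Step 18
Reactants: 25 epoxy aldehyde
Product: 26 β-hydroxy ester (C8 carbinol bearing C17H(CH3)–CO2CH3; mixture of diastereomers at C8 and C17)
Conditions: methyl propanoate, LiN(iPr)2, THF, −78 °C; then 25, −78 °C; aq. NH4Cl
Reagents that add atoms: methyl propanoate, CCC(=O)OC
Why: Aldol addition of a lithium ester enolate, which at −78 °C adds to the aldehyde far faster than it attacks the hindered senecioate or the epoxide; both new centres are removed later.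

Step 19
Reactants: 26 β-hydroxy ester
Product: 27 β-keto ester
Conditions: DMP, NaHCO3, CH2Cl2, rt
Reagents that add atoms: none
Why: Dess–Martin oxidation of a β-hydroxy ester to the β-keto ester without retro-aldol cleavage.

Step 20
Reactants: 27 β-keto ester
Product: 29 (Z)-enol triflate (triflyloxy group on C8 cis to the ester on C17), via sodium enolate 28 (not isolated)
Conditions: NaH (1.05 equiv), Et2O/CH2Cl2, 0 °C; then N-(5-chloropyridin-2-yl)bis(trifluoromethanesulfonyl)imide, 0 °C → rt
Reagents that add atoms: N-(5-chloropyridin-2-yl)bis(trifluoromethanesulfonyl)imide, FC(F)(F)S(=O)(=O)N(c1ccc(Cl)cn1)S(=O)(=O)C(F)(F)F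
Why: O-Sulfonylation of a β-keto ester enolate; in a weakly coordinating solvent the sodium enolate is chelated by both carbonyl oxygens, which places the triflyloxy group cis to the ester. Only the doubly activated C17–H is removed by one equivalent of base.

Step 21
Reactants: 29 (Z)-enol triflate
Product: 30 (Z)-dienoate (vinyl group on C8 cis to the ester; its inner carbon is C7)
Conditions: CH2=CHMgBr (2.2 equiv), CuI (1.1 equiv), THF, −78 °C
Reagents that add atoms: vinylmagnesium bromide, C=C[Mg]Br
Why: Substitution of a β-triflyloxy enoate by a vinyl cuprate (addition–elimination at copper) proceeds with retention of alkene geometry; at −78 °C the esters, the epoxide and the alkenyl iodide do not react with the cuprate, which is why copper is used here and palladium is not.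

Step 22
Reactants: 30 (Z)-dienoate
Product: 31 C14 alcohol
Conditions: HF·pyridine, pyridine, THF, 0 °C → rt
Reagents that add atoms: none
Why: Fluoride-mediated desilylation in a buffered acidic medium, which spares the trisubstituted epoxide and does not let the senecioate migrate from O2 to O14 as a basic fluoride source could.

Step 23
Reactants: 31 C14 alcohol
Product: 32 C14 acetate
Conditions: Ac2O, pyridine, 4-(dimethylamino)pyridine (cat.), CH2Cl2, rt
Reagents that add atoms: acetic anhydride, CC(=O)OC(C)=O
Why: Nucleophile-catalysed acetylation of the axial secondary alcohol; it is the only free hydroxyl, so the two esters of the target are differentiated.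

Step 24
Reactants: 32 C14 acetate
Product: 34 (Z)-aldehyde ester (C7 aldehyde on C8, cis to the methyl ester), via vicinal diol 33 (not isolated)
Conditions: OsO4 (2 mol%), NaIO4, 2,6-lutidine, dioxane/H2O, rt
Reagents that add atoms: NaIO4 (oxygen passed on through catalytic OsO4), [Na+].[O-]I(=O)(=O)=O
Why: Lemieux–Johnson oxidation: OsO4 dihydroxylates the terminal alkene of the dienoate, the least hindered alkene and the one remote from the ester, ahead of the iodo-substituted and the two enoate alkenes. Periodate, present from the start, should cleave the diol before its secondary hydroxyl can lactonise onto the cis ester.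

Step 25
Reactants: 34 (Z)-aldehyde ester
Product: 36 malayenolide D, via macrocyclic hydroxy ester 35 (not isolated)
Conditions: CrCl2 (10 equiv), NiCl2 (cat.), degassed DMSO, rt, high dilution
Reagents that add atoms: none
Why: Nozaki–Hiyama–Kishi reaction: zerovalent nickel inserts into the alkenyl iodide with retention of the Z geometry, transmetallation to trivalent chromium gives an alkenylchromium species that adds only to the aldehyde and closes the ten-membered ring at C6–C7, and the chromium alkoxide, held cis to the methyl ester on C8=C17, lactonises to the butenolide. C7 is set under substrate control by the conformation of the closing ring; esters and the epoxide are inert to the reagent.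

## Compound list

1 | (E)-pent-2-enal | CC/C=C/C=O | starting material
2 | (1E,3E)-1-(tert-butyldimethylsilyloxy)penta-1,3-diene | C/C=C/C=C/O[Si](C)(C)C(C)(C)C | intermediate
3 | propane-1,3-diol | OCCCO | starting material
4 | 3-(4-methoxybenzyloxy)propan-1-ol | OCCCOCc1ccc(OC)cc1 | intermediate
5 | 3-(4-methoxybenzyloxy)propanal | O=CCCOCc1ccc(OC)cc1 | intermediate
6 | 2-(triphenylphosphoranylidene)propanal | CC(C=O)=P(c1ccccc1)(c1ccccc1)c1ccccc1 | starting material
7 | (E)-5-(4-methoxybenzyloxy)-2-methylpent-2-enal | O=C/C(C)=C/CCOCc1ccc(OC)cc1 | intermediate
8 | ring A aldehyde, (1R,2S,5R,6S)-2-(tert-butyldimethylsilyloxy)-6-[2-(4-methoxybenzyloxy)ethyl]-1,5-dimethylcyclohex-3-ene-1-carbaldehyde | CC(C)(C)[Si](C)(C)O[C@H]1C=C[C@@H](C)[C@H](CCOCc2ccc(OC)cc2)[C@@]1(C)C=O | intermediate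
9 | methyl carbinols (both C2 epimers) | CC(C)(C)[Si](C)(C)O[C@H]1C=C[C@@H](C)[C@H](CCOCc2ccc(OC)cc2)[C@@]1(C)C(C)O | intermediate
10 | ring A methyl ketone | CC(C)(C)[Si](C)(C)O[C@H]1C=C[C@@H](C)[C@H](CCOCc2ccc(OC)cc2)[C@@]1(C)C(C)=O | intermediate
11 | C12 catechol boronate | CC(C)(C)[Si](C)(C)O[C@H]1C[C@H](B2Oc3ccccc3O2)[C@@H](C)[C@H](CCOCc2ccc(OC)cc2)[C@@]1(C)C(C)=O | intermediate
12 | ring A hydroxy ketone (12-OH) | CC(C)(C)[Si](C)(C)O[C@H]1C[C@H](O)[C@@H](C)[C@H](CCOCc2ccc(OC)cc2)[C@@]1(C)C(C)=O | intermediate
13 | C12 N-(methoxycarbonyl)sulfamate ester, triethylammonium salt | CC(C)(C)[Si](C)(C)O[C@H]1C[C@H](OS(=O)(=O)[N-]C(=O)OC)[C@@H](C)[C@H](CCOCc2ccc(OC)cc2)[C@@]1(C)C(C)=O.CC[NH+](CC)CC | intermediate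
14 | Δ11 methyl ketone | CC(C)(C)[Si](C)(C)O[C@H]1CC=C(C)[C@H](CCOCc2ccc(OC)cc2)[C@@]1(C)C(C)=O | intermediate
15 | prop-2-yn-1-ol | C#CCO | starting material
16 | cyclic alkenylmagnesium alkoxide (4-methyl-2,5-dihydro-1,2-oxamagnesole) | CC1=C[Mg]OC1 | intermediate
17 | (Z)-3-iodo-2-methylprop-2-en-1-ol | OC/C(C)=C\I | intermediate
18 | (Z)-3-bromo-1-iodo-2-methylprop-1-ene | BrC/C(C)=C\I | intermediate
19 | lithium enolate of 14 | CC(C)(C)[Si](C)(C)O[C@H]1CC=C(C)[C@H](CCOCc2ccc(OC)cc2)[C@@]1(C)C(=C)O[Li] | intermediate
20 | chain ketone | CC(C)(C)[Si](C)(C)O[C@H]1CC=C(C)[C@H](CCOCc2ccc(OC)cc2)[C@@]1(C)C(=O)CC/C(C)=C\I | intermediate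
21 | (2S)-alcohol | CC(C)(C)[Si](C)(C)O[C@H]1CC=C(C)[C@H](CCOCc2ccc(OC)cc2)[C@@]1(C)[C@@H](O)CC/C(C)=C\I | intermediate
22 | senecioate | CC(C)(C)[Si](C)(C)O[C@H]1CC=C(C)[C@H](CCOCc2ccc(OC)cc2)[C@@]1(C)[C@@H](OC(=O)C=C(C)C)CC/C(C)=C\I | intermediate
23 | primary alcohol (C8–OH) | CC(C)(C)[Si](C)(C)O[C@H]1CC=C(C)[C@H](CCO)[C@@]1(C)[C@@H](OC(=O)C=C(C)C)CC/C(C)=C\I | intermediate
24 | epoxy alcohol | CC(C)(C)[Si](C)(C)O[C@H]1C[C@@H]2O[C@]2(C)[C@H](CCO)[C@@]1(C)[C@@H](OC(=O)C=C(C)C)CC/C(C)=C\I | intermediate
25 | epoxy aldehyde | CC(C)(C)[Si](C)(C)O[C@H]1C[C@@H]2O[C@]2(C)[C@H](CC=O)[C@@]1(C)[C@@H](OC(=O)C=C(C)C)CC/C(C)=C\I | intermediate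
26 | β-hydroxy ester (mixture at C8 and C17) | CC(C)(C)[Si](C)(C)O[C@H]1C[C@@H]2O[C@]2(C)[C@H](CC(O)C(C)C(=O)OC)[C@@]1(C)[C@@H](OC(=O)C=C(C)C)CC/C(C)=C\I | intermediate
27 | β-keto ester (mixture at C17) | CC(C)(C)[Si](C)(C)O[C@H]1C[C@@H]2O[C@]2(C)[C@H](CC(=O)C(C)C(=O)OC)[C@@]1(C)[C@@H](OC(=O)C=C(C)C)CC/C(C)=C\I | intermediate
28 | chelated sodium enolate of 27 | CC(C)(C)[Si](C)(C)O[C@H]1C[C@@H]2O[C@]2(C)[C@H](C/C(O[Na])=C(\C)C(=O)OC)[C@@]1(C)[C@@H](OC(=O)C=C(C)C)CC/C(C)=C\I | intermediate
29 | (Z)-enol triflate | CC(C)(C)[Si](C)(C)O[C@H]1C[C@@H]2O[C@]2(C)[C@H](C/C(OS(=O)(=O)C(F)(F)F)=C(\C)C(=O)OC)[C@@]1(C)[C@@H](OC(=O)C=C(C)C)CC/C(C)=C\I | intermediate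
30 | (Z)-dienoate | CC(C)(C)[Si](C)(C)O[C@H]1C[C@@H]2O[C@]2(C)[C@H](C/C(C=C)=C(\C)C(=O)OC)[C@@]1(C)[C@@H](OC(=O)C=C(C)C)CC/C(C)=C\I | intermediate
31 | C14 alcohol | O[C@H]1C[C@@H]2O[C@]2(C)[C@H](C/C(C=C)=C(\C)C(=O)OC)[C@@]1(C)[C@@H](OC(=O)C=C(C)C)CC/C(C)=C\I | intermediate
32 | C14 acetate | CC(=O)O[C@H]1C[C@@H]2O[C@]2(C)[C@H](C/C(C=C)=C(\C)C(=O)OC)[C@@]1(C)[C@@H](OC(=O)C=C(C)C)CC/C(C)=C\I | intermediate
33 | vicinal diol from 32 | CC(=O)O[C@H]1C[C@@H]2O[C@]2(C)[C@H](C/C(C(O)CO)=C(\C)C(=O)OC)[C@@]1(C)[C@@H](OC(=O)C=C(C)C)CC/C(C)=C\I | intermediate
34 | (Z)-aldehyde ester | CC(=O)O[C@H]1C[C@@H]2O[C@]2(C)[C@H](C/C(C=O)=C(\C)C(=O)OC)[C@@]1(C)[C@@H](OC(=O)C=C(C)C)CC/C(C)=C\I | intermediate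
35 | macrocyclic hydroxy ester (7S) | CC(=O)O[C@H]1C[C@@H]2O[C@]2(C)[C@@H]2C/C(=C(\C)C(=O)OC)[C@@H](O)/C=C(/C)CC[C@H](OC(=O)C=C(C)C)[C@@]12C | intermediate
36 | malayenolide D | CC(=O)O[C@H]1C[C@@H]2O[C@]2(C)[C@@H]2CC3=C(C)C(=O)O[C@H]3/C=C(/C)CC[C@H](OC(=O)C=C(C)C)[C@@]12C | target

## Step count and least certain steps

Total: 25 steps. Longest linear sequence: 22 steps, from propane-1,3-diol (steps 2–9 and 12–25).

**Step 5 (key step).** Most likely failure: the Lewis acid diverts the silyl dienol ether into a vinylogous Mukaiyama-type addition to the formyl group, or desilylates it, faster than the hindered trisubstituted enal undergoes cycloaddition. In addition, the α-methyl group erodes the endo preference, and facial discrimination may be incomplete.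
Fallback: from 2 and 7, promotion with Et2AlCl in CH2Cl2 at −78 → −20 °C, the mildest established activation for this pair of components, would give 8 as a racemate together with its mirror image, the ent-ring A aldehyde F1. Resolution by preparative chromatography on a chiral stationary phase returns to the route at 8.

**Step 8.** Most likely failure: delivery of boron to C13 next to the allylic oxygen, isomerisation of the alkene toward the silyl enol ether by the rhodium hydride, or slow reduction of the ketone by the borane.

**Step 16.** Most likely failure: too weak a delivery from the flexible, bishomoallylic C8 hydroxyl, so that the alkene reacts slowly or with loss of facial control.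
Fallback: from 22, epoxidation before removal of the benzyl ether with 3-chloroperoxybenzoic acid (NaHCO3, CH2Cl2, 0 °C) under steric control would give the 4-methoxybenzyl-protected epoxide F2. The axial C14 silyloxy group shields the face of C12, where bonding to the peracid oxygen is most advanced, though the axial C1 methyl opposes it on the other face. Cleavage of the ether with DDQ returns to the route at 24.

**Step 25.** Most likely failure: closure of the ring through the other face of the aldehyde, giving the C7 epimer. Substrate control in a ten-membered ring closure cannot be predicted with confidence. Slow closure would also leave room for single-electron reduction of the doubly activated aldehyde by divalent chromium.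
Fallback: from 34, the ring closure would then give mainly 7-epi-malayenolide D F3. Its C7 centre is the γ-carbon of a butenolide and can be erased: iPr3SiOTf and Et3N at −78 °C would convert F3 into the 2-silyloxyfuran F4. Desilylation with Bu4NF buffered by acetic acid at low temperature reprotonates C7 from the more accessible face of the ring, with equilibration by a tertiary amine as a further lever, and returns to the route at 36.

## Further compounds

F1 | step 5 | ent-ring A aldehyde (mirror image of 8) | CC(C)(C)[Si](C)(C)O[C@@H]1C=C[C@H](C)[C@@H](CCOCc2ccc(OC)cc2)[C@]1(C)C=O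
F2 | step 16 | 4-methoxybenzyl-protected 11,12-epoxide of 22 | CC(C)(C)[Si](C)(C)O[C@H]1C[C@@H]2O[C@]2(C)[C@H](CCOCc2ccc(OC)cc2)[C@@]1(C)[C@@H](OC(=O)C=C(C)C)CC/C(C)=C\I
F3 | step 25 | 7-epi-malayenolide D | CC(=O)O[C@H]1C[C@@H]2O[C@]2(C)[C@@H]2CC3=C(C)C(=O)O[C@@H]3/C=C(/C)CC[C@H](OC(=O)C=C(C)C)[C@@]12C
F4 | step 25 | 2-(triisopropylsilyloxy)furan derived from F3 | CC(=O)O[C@H]1C[C@@H]2O[C@]2(C)[C@@H]2Cc3c(C)c(O[Si](C(C)C)(C(C)C)C(C)C)oc3/C=C(/C)CC[C@H](OC(=O)C=C(C)C)[C@@]12C
A1 | alternative 1 | fourteen-membered 1,14-epoxy-10Z-ene cembranoid butenolide | C[C@]12O[C@H]1CC/C(C)=C\CC1=C(C)C(=O)O[C@H]1/C=C(/C)CC[C@@H]2OC(=O)C=C(C)C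
A2 | alternative 1 | 14-hydroxy-11-ene briarane (deacetyl, desepoxy 36) | O[C@H]1CC=C(C)[C@@H]2CC3=C(C)C(=O)O[C@H]3/C=C(/C)CC[C@H](OC(=O)C=C(C)C)[C@@]12C
A3 | alternative 2 | ring A C9 Grignard reagent | CC(C)(C)[Si](C)(C)O[C@H]1C[C@@H]2O[C@]2(C)[C@H](C[Mg]Br)[C@@]1(C)[C@@H](O[Si](CC)(CC)CC)C=C
A4 | alternative 2 | C7 alkynol, 2-(triethylsilyl)hept-2-en-5-yn-4-ol | CC#C[C@@H](O)/C=C(/C)[Si](CC)(CC)CC
A5 | alternative 2 | Z-γ-hydroxy enoic acid (open form of the butenolide) | CC(C)(C)[Si](C)(C)O[C@H]1C[C@@H]2O[C@]2(C)[C@H](C/C(=C(\C)C(=O)O)[C@@H](O)/C=C(/C)[Si](CC)(CC)CC)[C@@]1(C)[C@@H](O[Si](CC)(CC)CC)C=C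
A6 | alternative 3 | seco N-hydroxyphthalimide ester with C5 alkenyl bromide | CC(=O)O[C@H]1C[C@@H]2O[C@]2(C)[C@H](CC2=C(C)C(=O)O[C@H]2/C=C(/C)Br)[C@@]1(C)[C@@H](O[Si](C)(C)C(C)(C)C)CCC(=O)ON1C(=O)c2ccccc2C1=O
A7 | alternative 3 | 2-O-silyl-2-desenecioyl malayenolide D | CC(=O)O[C@H]1C[C@@H]2O[C@]2(C)[C@@H]2CC3=C(C)C(=O)O[C@H]3/C=C(/C)CC[C@H](O[Si](C)(C)C(C)(C)C)[C@@]12C
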